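**Retrosynthetic overview**

1. Feature used: with the side chain numbered C1'–C9' from lactone C5, the ring oxygen O1 on C5 is homoallylic to the C2'=C3' alkene (O1–C5–C1'–C2'=C3'). A silicon atom on O1 therefore reaches C2' through a five-membered O1–Si–C2'–C1'–C5 ring and places the CH2OH carbon on C3', cis to silicon and so trans to C1'.
2. Butenolide (ring B) is made last: C3–C4 by Dieckmann closure of the O-acetyl α-hydroxy ester, C4–CH2OH by triflation and Stille hydroxymethylation.
3. C3'–CHO and C2'–Si come from a silicon-tethered, rhodium-catalysed silylformylation of the C2'≡C3' alkyne, which closes a temporary 1-oxa-2-silacyclopentane (ring C); protodesilylation and reduction follow.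
4. C1'–C2' comes from acetylide opening of methyl (S)-glycidate, which supplies C5 as (S); C4'–C5' comes from Negishi coupling of the (E)-alkenyl iodide made from dihydro-β-ionone (cyclohexene ring A is bought in).
5. Ring order: ring A from the start; temporary ring C in step 8, opened in step 9; ring B in step 13.

Key step: step 8

Remark: the labels O1, C2–C5 (butenolide) and C1'–C9' (side chain from C5) of the target are kept for all intermediates; the target's single stereocentre C5 is (S) and both chain alkenes are (E).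

**Route**

Step 1
Reactants: 1 dihydro-β-ionone [4-(2,6,6-trimethylcyclohex-1-en-1-yl)butan-2-one]
Product: 3 2-(but-3-yn-1-yl)-1,3,3-trimethylcyclohex-1-ene, via enol phosphate 2 (not isolated)
Conditions: LiN(iPr)2, THF, −78 °C; ClP(O)(OEt)2, −78 °C to rt; then LiN(iPr)2 (2.3 equiv), −78 °C to rt; H2O
Reagents that add atoms: none
Why: Kinetic deprotonation at the methyl group, O-phosphorylation and amide-induced β-elimination of diethyl phosphate from the terminal enol phosphate (methyl ketone to alkyne conversion) should give the terminal alkyne, held as its acetylide until work-up.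

Step 2
Reactants: 3 2-(but-3-yn-1-yl)-1,3,3-trimethylcyclohex-1-ene
Product: 5 (E)-2-(4-iodo-3-methylbut-3-en-1-yl)-1,3,3-trimethylcyclohex-1-ene, via alkenylalane 4 (not isolated)
Conditions: Me3Al, Cp2ZrCl2 (cat.), CH2Cl2, 0 °C to rt; then I2, THF, −30 to 0 °C
Reagents that add atoms: trimethylaluminium, C[Al](C)C; iodine, II
Why: Zirconium-catalysed carboalumination (Negishi carboalumination) adds CH3 and Al syn with aluminium on the terminal carbon, and iodinolysis with retention should give the (E)-iodide, the tetrasubstituted ring alkene being inert.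

Step 3
Reactants: 6 4-(trimethylsilyl)but-3-yn-1-ol
Product: 7 (4-iodobut-1-yn-1-yl)trimethylsilane
Conditions: I2, PPh3, imidazole, CH2Cl2, 0 °C to rt
Reagents that add atoms: iodine, II
Why: Appel-type iodination, in which the alkoxyphosphonium ion of the primary alcohol is displaced by iodide in an SN2 step.

Step 4
Reactants: 7 (4-iodobut-1-yn-1-yl)trimethylsilane; 5 (E)-2-(4-iodo-3-methylbut-3-en-1-yl)-1,3,3-trimethylcyclohex-1-ene
Product: 9 trimethyl[(E)-6-methyl-8-(2,6,6-trimethylcyclohex-1-en-1-yl)oct-5-en-1-yn-1-yl]silane, via alkylzinc iodide 8 (not isolated)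
Conditions: Zn dust (activated with BrCH2CH2Br, Me3SiCl), THF, 40 °C; then 5, Pd(PPh3)4 (5 mol %), THF, rt to 45 °C
Reagents that add atoms: none
Why: Negishi coupling, in which zinc inserts into the primary C–I bond and the alkylzinc iodide couples with the alkenyl iodide at zerovalent palladium with retention of the (E) geometry, the silyl group keeping the alkyne terminus inert.

Step 5
Reactants: 9 trimethyl[(E)-6-methyl-8-(2,6,6-trimethylcyclohex-1-en-1-yl)oct-5-en-1-yn-1-yl]silane
Product: 10 (E)-2-(3-methyloct-3-en-7-yn-1-yl)-1,3,3-trimethylcyclohex-1-ene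
Conditions: K2CO3, MeOH, rt
Reagents that add atoms: none
Why: Methanolysis of the alkynylsilane (methoxide attack on silicon, protonation of the acetylide) frees the terminal alkyne without touching the alkenes.

Step 6
Reactants: 10 (E)-2-(3-methyloct-3-en-7-yn-1-yl)-1,3,3-trimethylcyclohex-1-ene; 11 methyl (S)-glycidate [methyl (2S)-oxirane-2-carboxylate]
Product: 13 methyl (2S,8E)-2-hydroxy-9-methyl-11-(2,6,6-trimethylcyclohex-1-en-1-yl)undec-8-en-4-ynoate, via lithium acetylide 12 (not isolated)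
Conditions: n-BuLi, THF, −78 °C; BF3·OEt2, −78 °C; then 11, −78 °C
Reagents that add atoms: none
Why: Yamaguchi-type alkynylation, in which the alkynyl–BF3 species opens the BF3-activated epoxide by SN2 attack at the unsubstituted C3 at −78 °C faster than it adds to the ester, so that the untouched (S) centre of 11 becomes C5 of the target.

Step 7
Reactants: 13 methyl (2S,8E)-2-hydroxy-9-methyl-11-(2,6,6-trimethylcyclohex-1-en-1-yl)undec-8-en-4-ynoate; 14 chlorodiisopropylsilane
Product: 15 methyl (2S,8E)-2-[(diisopropylsilyl)oxy]-9-methyl-11-(2,6,6-trimethylcyclohex-1-en-1-yl)undec-8-en-4-ynoate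
Conditions: iPr2SiHCl, Et3N, DMAP (cat.), CH2Cl2, 0 °C to rt
Reagents that add atoms: chlorodiisopropylsilane (14), CC(C)[SiH](Cl)C(C)C
Why: Amine-promoted O-silylation of the secondary alcohol by the chlorosilane leaves the Si–H bond and the stereocentre intact, and the two isopropyl groups make the hydrosilyl ether robust enough to handle.

Step 8
Reactants: 15 methyl (2S,8E)-2-[(diisopropylsilyl)oxy]-9-methyl-11-(2,6,6-trimethylcyclohex-1-en-1-yl)undec-8-en-4-ynoate
Product: 16 methyl (3Z,5S)-2,2-diisopropyl-3-[(5E)-6-methyl-1-oxo-8-(2,6,6-trimethylcyclohex-1-en-1-yl)oct-5-en-2-ylidene]-1,2-oxasilolane-5-carboxylate (formyl on C3', cis to Si and trans to C1')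
Conditions: Rh(acac)(CO)2 (3 mol %), CO (60 bar), toluene, 60 °C
Reagents that add atoms: carbon monoxide, [C-]#[O+]
Why: The Si–H bond adds oxidatively to monovalent rhodium, the Si–Rh bond adds syn across the C2'≡C3' alkyne with silicon going to C2', CO inserts into the C3'–Rh bond and acyl–hydride reductive elimination releases the enal. The closest known reaction type is the rhodium-catalysed intramolecular silylformylation of homopropargylic hydrosilyl ethers. The one ring closed, the 1-oxa-2-silacyclopentane, forms in the 5-exo-dig mode by attack of silicon on C2'. No stereocentre is created; the (Z) geometry of the exocyclic alkene follows from the syn addition, and C5 is a spectator. The step needs regioselective and syn delivery of Si and CHO and chemoselectivity for the alkyne: the five-membered tether from O1 on C5 secures the first two (6-endo closure is strained), CO pressure suppresses plain hydrosilylation, and the tri- and tetrasubstituted alkenes are inert to the phosphine-free rhodium carbonyl at this temperature.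

Step 9
Reactants: 16 methyl (3Z,5S)-2,2-diisopropyl-3-[(5E)-6-methyl-1-oxo-8-(2,6,6-trimethylcyclohex-1-en-1-yl)oct-5-en-2-ylidene]-1,2-oxasilolane-5-carboxylate
Product: 17 methyl (2S,4E,8E)-5-formyl-2-hydroxy-9-methyl-11-(2,6,6-trimethylcyclohex-1-en-1-yl)undeca-4,8-dienoate
Conditions: Bu4NF·3H2O, THF, 0 °C to rt
Reagents that add atoms: none
Why: Fluoride adds to the strained alkoxysilane to give a pentacoordinate siliconate whose C2'–Si bond is protonated with retention (protodesilylation) while the Si–O bond is cleaved as well, and the resulting (E)-2-alkyl enal is also the thermodynamically preferred isomer.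

Step 10
Reactants: 17 methyl (2S,4E,8E)-5-formyl-2-hydroxy-9-methyl-11-(2,6,6-trimethylcyclohex-1-en-1-yl)undeca-4,8-dienoate
Product: 18 methyl (2S,4E,8E)-2-hydroxy-5-(hydroxymethyl)-9-methyl-11-(2,6,6-trimethylcyclohex-1-en-1-yl)undeca-4,8-dienoate
Conditions: NaBH4, CeCl3·7H2O, MeOH, −40 °C
Reagents that add atoms: none
Why: Luche reduction gives clean 1,2-reduction of the enal at low temperature, where the methyl ester is not reduced and no stereocentre is formed.

Step 11
Reactants: 18 methyl (2S,4E,8E)-2-hydroxy-5-(hydroxymethyl)-9-methyl-11-(2,6,6-trimethylcyclohex-1-en-1-yl)undeca-4,8-dienoate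
Product: 19 methyl (2S,4E,8E)-5-{[(tert-butyldimethylsilyl)oxy]methyl}-2-hydroxy-9-methyl-11-(2,6,6-trimethylcyclohex-1-en-1-yl)undeca-4,8-dienoate
Conditions: TBSCl (1.05 equiv), imidazole, CH2Cl2, −20 to 0 °C
Reagents that add atoms: tert-butyldimethylsilyl chloride, CC(C)(C)[Si](C)(C)Cl
Why: Silylation is selective for the primary allylic alcohol over the more hindered and less nucleophilic secondary hydroxyl next to the ester.

Step 12
Reactants: 19 methyl (2S,4E,8E)-5-{[(tert-butyldimethylsilyl)oxy]methyl}-2-hydroxy-9-methyl-11-(2,6,6-trimethylcyclohex-1-en-1-yl)undeca-4,8-dienoate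
Product: 20 methyl (2S,4E,8E)-2-acetoxy-5-{[(tert-butyldimethylsilyl)oxy]methyl}-9-methyl-11-(2,6,6-trimethylcyclohex-1-en-1-yl)undeca-4,8-dienoate
Conditions: Ac2O, pyridine, DMAP (cat.), CH2Cl2, 0 °C to rt
Reagents that add atoms: acetic anhydride, CC(=O)OC(C)=O
Why: DMAP-catalysed acylation of the secondary alcohol, under which the silyl ether and the stereocentre are stable.

Step 13
Reactants: 20 methyl (2S,4E,8E)-2-acetoxy-5-{[(tert-butyldimethylsilyl)oxy]methyl}-9-methyl-11-(2,6,6-trimethylcyclohex-1-en-1-yl)undeca-4,8-dienoate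
Product: 21 (5S)-5-[(2E,6E)-3-{[(tert-butyldimethylsilyl)oxy]methyl}-7-methyl-9-(2,6,6-trimethylcyclohex-1-en-1-yl)nona-2,6-dien-1-yl]-4-hydroxyfuran-2(5H)-one
Conditions: LiN(SiMe3)2 (2.5 equiv), THF, −78 °C; then cold 1 M HCl
Reagents that add atoms: none
Why: Dieckmann condensation, in which the kinetically formed acetate enolate attacks the methyl ester in a 5-exo-trig closure and loss of methoxide gives the tetronic acid, whose anion resists further deprotonation at C5, so the (S) centre should be kept.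

Step 14
Reactants: 21 (5S)-5-[(2E,6E)-3-{[(tert-butyldimethylsilyl)oxy]methyl}-7-methyl-9-(2,6,6-trimethylcyclohex-1-en-1-yl)nona-2,6-dien-1-yl]-4-hydroxyfuran-2(5H)-one
Product: 22 (2S)-2-[(2E,6E)-3-{[(tert-butyldimethylsilyl)oxy]methyl}-7-methyl-9-(2,6,6-trimethylcyclohex-1-en-1-yl)nona-2,6-dien-1-yl]-5-oxo-2,5-dihydrofuran-3-yl trifluoromethanesulfonate
Conditions: Tf2O, iPr2NEt, CH2Cl2, −78 °C
Reagents that add atoms: trifluoromethanesulfonic anhydride, O=S(=O)(OS(=O)(=O)C(F)(F)F)C(F)(F)F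
Why: O-Sulfonylation of the acidic enol of the tetronic acid gives the vinylogous acyl triflate, the low temperature and hindered base avoiding deprotonation at C5.

Step 15
Reactants: 22 (2S)-2-[(2E,6E)-3-{[(tert-butyldimethylsilyl)oxy]methyl}-7-methyl-9-(2,6,6-trimethylcyclohex-1-en-1-yl)nona-2,6-dien-1-yl]-5-oxo-2,5-dihydrofuran-3-yl trifluoromethanesulfonate
Product: 23 (5S)-5-[(2E,6E)-3-{[(tert-butyldimethylsilyl)oxy]methyl}-7-methyl-9-(2,6,6-trimethylcyclohex-1-en-1-yl)nona-2,6-dien-1-yl]-4-(hydroxymethyl)furan-2(5H)-one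
Conditions: Bu3SnCH2OH, Pd(PPh3)4 (5 mol %), LiCl, 1,4-dioxane, 80 °C
Reagents that add atoms: (tributylstannyl)methanol, CCCC[Sn](CO)(CCCC)CCCC
Why: Stille coupling, in which the electron-poor enol triflate adds to zerovalent palladium, chloride replaces triflate on the metal and the α-oxygenated CH2OH group transfers from tin in preference to butyl under neutral conditions that do not endanger C5.

Step 16
Reactants: 23 (5S)-5-[(2E,6E)-3-{[(tert-butyldimethylsilyl)oxy]methyl}-7-methyl-9-(2,6,6-trimethylcyclohex-1-en-1-yl)nona-2,6-dien-1-yl]-4-(hydroxymethyl)furan-2(5H)-one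
Product: 24 (5S)-4-(hydroxymethyl)-5-[(2E,6E)-3-(hydroxymethyl)-7-methyl-9-(2,6,6-trimethylcyclohex-1-en-1-yl)nona-2,6-dien-1-yl]furan-2(5H)-one (target)
Conditions: HF·pyridine, pyridine, THF, 0 °C to rt
Reagents that add atoms: none
Why: Fluoride cleavage of the primary silyl ether under buffered, weakly acidic conditions should spare the base-sensitive stereocentre of the butenolide and the acid-sensitive alkenes.

**Compound list**

1 | dihydro-β-ionone, 4-(2,6,6-trimethylcyclohex-1-en-1-yl)butan-2-one | CC1=C(CCC(C)=O)C(C)(C)CCC1 | starting material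
2 | diethyl 4-(2,6,6-trimethylcyclohex-1-en-1-yl)but-1-en-2-yl phosphate | CC1=C(CCC(=C)OP(=O)(OCC)OCC)C(C)(C)CCC1 | intermediate
3 | 2-(but-3-yn-1-yl)-1,3,3-trimethylcyclohex-1-ene | CC1=C(CCC#C)C(C)(C)CCC1 | intermediate
4 | dimethyl[(E)-2-methyl-4-(2,6,6-trimethylcyclohex-1-en-1-yl)but-1-en-1-yl]alane | CC1=C(CC/C(C)=C/[Al](C)C)C(C)(C)CCC1 | intermediate
5 | (E)-2-(4-iodo-3-methylbut-3-en-1-yl)-1,3,3-trimethylcyclohex-1-ene | CC1=C(CC/C(C)=C/I)C(C)(C)CCC1 | intermediate
6 | 4-(trimethylsilyl)but-3-yn-1-ol | C[Si](C)(C)C#CCCO | starting material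
7 | (4-iodobut-1-yn-1-yl)trimethylsilane | C[Si](C)(C)C#CCCI | intermediate
8 | iodo[4-(trimethylsilyl)but-3-yn-1-yl]zinc | C[Si](C)(C)C#CCC[Zn]I | intermediate
9 | trimethyl[(E)-6-methyl-8-(2,6,6-trimethylcyclohex-1-en-1-yl)oct-5-en-1-yn-1-yl]silane | CC1=C(CC/C(C)=C/CCC#C[Si](C)(C)C)C(C)(C)CCC1 | intermediate
10 | (E)-2-(3-methyloct-3-en-7-yn-1-yl)-1,3,3-trimethylcyclohex-1-ene | CC1=C(CC/C(C)=C/CCC#C)C(C)(C)CCC1 | intermediate
11 | methyl (S)-glycidate, methyl (2S)-oxirane-2-carboxylate | COC(=O)[C@@H]1CO1 | starting material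
12 | [(E)-6-methyl-8-(2,6,6-trimethylcyclohex-1-en-1-yl)oct-5-en-1-yn-1-yl]lithium | CC1=C(CC/C(C)=C/CCC#C[Li])C(C)(C)CCC1 | intermediate
13 | methyl (2S,8E)-2-hydroxy-9-methyl-11-(2,6,6-trimethylcyclohex-1-en-1-yl)undec-8-en-4-ynoate | CC1=C(CC/C(C)=C/CCC#CC[C@@H](C(=O)OC)O)C(C)(C)CCC1 | intermediate
14 | chlorodiisopropylsilane | CC(C)[SiH](Cl)C(C)C | starting material
15 | methyl (2S,8E)-2-[(diisopropylsilyl)oxy]-9-methyl-11-(2,6,6-trimethylcyclohex-1-en-1-yl)undec-8-en-4-ynoate | CC1=C(CC/C(C)=C/CCC#CC[C@@H](C(=O)OC)O[SiH](C(C)C)C(C)C)C(C)(C)CCC1 | intermediate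
16 | methyl (3Z,5S)-2,2-diisopropyl-3-[(5E)-6-methyl-1-oxo-8-(2,6,6-trimethylcyclohex-1-en-1-yl)oct-5-en-2-ylidene]-1,2-oxasilolane-5-carboxylate | CC1=C(CC/C(C)=C/CC/C(C=O)=C2\C[C@@H](C(=O)OC)O[Si]2(C(C)C)C(C)C)C(C)(C)CCC1 | intermediate
17 | methyl (2S,4E,8E)-5-formyl-2-hydroxy-9-methyl-11-(2,6,6-trimethylcyclohex-1-en-1-yl)undeca-4,8-dienoate | CC1=C(CC/C(C)=C/CC/C(C=O)=C\C[C@@H](C(=O)OC)O)C(C)(C)CCC1 | intermediate
18 | methyl (2S,4E,8E)-2-hydroxy-5-(hydroxymethyl)-9-methyl-11-(2,6,6-trimethylcyclohex-1-en-1-yl)undeca-4,8-dienoate | CC1=C(CC/C(C)=C/CC/C(CO)=C\C[C@@H](C(=O)OC)O)C(C)(C)CCC1 | intermediate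
19 | methyl (2S,4E,8E)-5-{[(tert-butyldimethylsilyl)oxy]methyl}-2-hydroxy-9-methyl-11-(2,6,6-trimethylcyclohex-1-en-1-yl)undeca-4,8-dienoate | CC1=C(CC/C(C)=C/CC/C(CO[Si](C)(C)C(C)(C)C)=C\C[C@@H](C(=O)OC)O)C(C)(C)CCC1 | intermediate
20 | methyl (2S,4E,8E)-2-acetoxy-5-{[(tert-butyldimethylsilyl)oxy]methyl}-9-methyl-11-(2,6,6-trimethylcyclohex-1-en-1-yl)undeca-4,8-dienoate | CC1=C(CC/C(C)=C/CC/C(CO[Si](C)(C)C(C)(C)C)=C\C[C@@H](C(=O)OC)OC(C)=O)C(C)(C)CCC1 | intermediate
21 | (5S)-5-[(2E,6E)-3-{[(tert-butyldimethylsilyl)oxy]methyl}-7-methyl-9-(2,6,6-trimethylcyclohex-1-en-1-yl)nona-2,6-dien-1-yl]-4-hydroxyfuran-2(5H)-one | CC1=C(CC/C(C)=C/CC/C(CO[Si](C)(C)C(C)(C)C)=C\C[C@@H]2OC(=O)C=C2O)C(C)(C)CCC1 | intermediate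
22 | (2S)-2-[(2E,6E)-3-{[(tert-butyldimethylsilyl)oxy]methyl}-7-methyl-9-(2,6,6-trimethylcyclohex-1-en-1-yl)nona-2,6-dien-1-yl]-5-oxo-2,5-dihydrofuran-3-yl trifluoromethanesulfonate | CC1=C(CC/C(C)=C/CC/C(CO[Si](C)(C)C(C)(C)C)=C\C[C@@H]2OC(=O)C=C2OS(=O)(=O)C(F)(F)F)C(C)(C)CCC1 | intermediate
23 | (5S)-5-[(2E,6E)-3-{[(tert-butyldimethylsilyl)oxy]methyl}-7-methyl-9-(2,6,6-trimethylcyclohex-1-en-1-yl)nona-2,6-dien-1-yl]-4-(hydroxymethyl)furan-2(5H)-one | CC1=C(CC/C(C)=C/CC/C(CO[Si](C)(C)C(C)(C)C)=C\C[C@@H]2OC(=O)C=C2CO)C(C)(C)CCC1 | intermediate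
24 | (5S)-4-(hydroxymethyl)-5-[(2E,6E)-3-(hydroxymethyl)-7-methyl-9-(2,6,6-trimethylcyclohex-1-en-1-yl)nona-2,6-dien-1-yl]furan-2(5H)-one | CC1=C(CC/C(C)=C/CC/C(=C\C[C@@H]2OC(=O)C=C2CO)CO)C(C)(C)CCC1 | target

**Step count**

Total: 16 steps. Longest linear sequence: 15 steps (1 to 24 through steps 1, 2 and 4 to 16).

**Steps most likely to fail, with fallbacks**

Step 8. After Si–H activation the alkyne may be hydrosilylated without CO insertion, or the internal alkyne may react too slowly, so that the formyl carbon is not installed on C3'. The fallback gives up the tether and forms the C2'=C3' alkene by a directed aldol condensation; it sets out from alkyne 10 and glycidate 11 and comes back at hydroxy enal 17. Alkyne 10 would be hydroborated at its terminal carbon with Cy2BH (THF, 0 °C) to dicyclohexyl[(1E,5E)-6-methyl-8-(2,6,6-trimethylcyclohex-1-en-1-yl)octa-1,5-dien-1-yl]borane F1 (not isolated) and oxidised with NaBO3·4H2O to (E)-6-methyl-8-(2,6,6-trimethylcyclohex-1-en-1-yl)oct-5-enal F2, in which the CH2 next to the formyl group is C3'. Condensation with tert-butylamine over MgSO4 would give the N-tert-butyl aldimine F3. Separately, 11 would be opened at C3 with CH2=CHMgBr and CuI (cat.) at −40 °C to methyl (S)-2-hydroxypent-4-enoate F4, silylated with Et3SiCl and imidazole to the triethylsilyl ether F5, and ozonised (O3, CH2Cl2, −78 °C; then PPh3) through the ozonide F6 (not isolated) to methyl (S)-4-oxo-2-[(triethylsilyl)oxy]butanoate F7. Deprotonation of F3 with LiN(iPr)2 at −78 °C and addition of F7 (Wittig directed aldol reaction) should give the β-hydroxy imine F8 (not isolated). Aqueous oxalic acid would then hydrolyse the imine, dehydrate the aldol to the thermodynamically preferred (E)-2-alkyl enal and remove the triethylsilyl group, which gives 17.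

Step 9. Fluoride may cleave only the Si–O bond and leave silicon on C2', or the basic medium may degrade the enal (γ-deprotonation, vinylogous elimination of the C5 oxygen) and epimerise or hydrolyse the α-hydroxy ester. The fallback cleaves the C–Si bond only after the aldehyde is gone; it sets out from 16 and comes back at diol 18. Luche reduction of 16 (NaBH4, CeCl3·7H2O, MeOH, −40 °C) would give the allylic alcohol methyl (3Z,5S)-3-[(5E)-1-hydroxy-6-methyl-8-(2,6,6-trimethylcyclohex-1-en-1-yl)oct-5-en-2-ylidene]-2,2-diisopropyl-1,2-oxasilolane-5-carboxylate F9. This non-conjugated alkenylsiloxane, assisted by the neighbouring hydroxyl, would be protodesilylated with retention by Bu4NF and CuI in THF at rt (or Bu4NF in DMF at 60 °C) to give 18 directly.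

Step 13. The amide base may enolise the α-acetoxy ester at C5 instead of the acetate methyl group, which would erode the stereocentre, or intermolecular Claisen and acetyl-transfer reactions may compete with ring closure. The fallback closes the ring by an intramolecular Wittig reaction without strong base; it sets out from 19 (so it replaces steps 12 and 13) and comes back at tetronic acid 21. Transesterification of 19 with allyl alcohol and Ti(OiPr)4 (cat.) at 80 °C would give prop-2-en-1-yl (2S,4E,8E)-5-{[(tert-butyldimethylsilyl)oxy]methyl}-2-hydroxy-9-methyl-11-(2,6,6-trimethylcyclohex-1-en-1-yl)undeca-4,8-dienoate F10. Ketenylidenetriphenylphosphorane (Ph3P=C=C=O, THF, 60 °C) should add the hydroxyl to give the O-(triphenylphosphoranylideneacetyl) ester ylide F11 (not isolated), which olefinates the allyl ester carbonyl to the allyl tetronate (5S)-4-(allyloxy)-5-[(2E,6E)-3-{[(tert-butyldimethylsilyl)oxy]methyl}-7-methyl-9-(2,6,6-trimethylcyclohex-1-en-1-yl)nona-2,6-dien-1-yl]furan-2(5H)-one F12. Deallylation with Pd(PPh3)4 (cat.) and morpholine in THF at rt would give 21.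

**Further compounds**

F1 | step 8 | dicyclohexyl[(1E,5E)-6-methyl-8-(2,6,6-trimethylcyclohex-1-en-1-yl)octa-1,5-dien-1-yl]borane | CC1=C(CC/C(C)=C/CC/C=C/B(C2CCCCC2)C2CCCCC2)C(C)(C)CCC1
F2 | step 8 | (E)-6-methyl-8-(2,6,6-trimethylcyclohex-1-en-1-yl)oct-5-enal | CC1=C(CC/C(C)=C/CCCC=O)C(C)(C)CCC1
F3 | step 8 | (1E,5E)-N-tert-butyl-6-methyl-8-(2,6,6-trimethylcyclohex-1-en-1-yl)oct-5-en-1-imine | CC1=C(CC/C(C)=C/CCC/C=N/C(C)(C)C)C(C)(C)CCC1
F4 | step 8 | methyl (S)-2-hydroxypent-4-enoate | C=CC[C@@H](C(=O)OC)O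
F5 | step 8 | methyl (S)-2-[(triethylsilyl)oxy]pent-4-enoate | C=CC[C@@H](C(=O)OC)O[Si](CC)(CC)CC
F6 | step 8 | methyl (2S)-3-(1,2,4-trioxolan-3-yl)-2-[(triethylsilyl)oxy]propanoate | C1OC(C[C@@H](C(=O)OC)O[Si](CC)(CC)CC)OO1
F7 | step 8 | methyl (S)-4-oxo-2-[(triethylsilyl)oxy]butanoate | O=CC[C@@H](C(=O)OC)O[Si](CC)(CC)CC
F8 | step 8 | methyl (2S,8E)-5-[(E)-(tert-butylimino)methyl]-4-hydroxy-9-methyl-2-[(triethylsilyl)oxy]-11-(2,6,6-trimethylcyclohex-1-en-1-yl)undec-8-enoate (mixture at C4 and C5) | CC1=C(CC/C(C)=C/CCC(/C=N/C(C)(C)C)C(O)C[C@@H](C(=O)OC)O[Si](CC)(CC)CC)C(C)(C)CCC1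
F9 | step 9 | methyl (3Z,5S)-3-[(5E)-1-hydroxy-6-methyl-8-(2,6,6-trimethylcyclohex-1-en-1-yl)oct-5-en-2-ylidene]-2,2-diisopropyl-1,2-oxasilolane-5-carboxylate | CC1=C(CC/C(C)=C/CC/C(CO)=C2\C[C@@H](C(=O)OC)O[Si]2(C(C)C)C(C)C)C(C)(C)CCC1
F10 | step 13 | prop-2-en-1-yl (2S,4E,8E)-5-{[(tert-butyldimethylsilyl)oxy]methyl}-2-hydroxy-9-methyl-11-(2,6,6-trimethylcyclohex-1-en-1-yl)undeca-4,8-dienoate | CC1=C(CC/C(C)=C/CC/C(CO[Si](C)(C)C(C)(C)C)=C\C[C@@H](C(=O)OCC=C)O)C(C)(C)CCC1
F11 | step 13 | prop-2-en-1-yl (2S,4E,8E)-5-{[(tert-butyldimethylsilyl)oxy]methyl}-9-methyl-2-{[(triphenyl-λ5-phosphanylidene)acetyl]oxy}-11-(2,6,6-trimethylcyclohex-1-en-1-yl)undeca-4,8-dienoate | CC1=C(CC/C(C)=C/CC/C(CO[Si](C)(C)C(C)(C)C)=C\C[C@@H](C(=O)OCC=C)OC(=O)C=P(c2ccccc2)(c2ccccc2)c2ccccc2)C(C)(C)CCC1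
F12 | step 13 | (5S)-4-(allyloxy)-5-[(2E,6E)-3-{[(tert-butyldimethylsilyl)oxy]methyl}-7-methyl-9-(2,6,6-trimethylcyclohex-1-en-1-yl)nona-2,6-dien-1-yl]furan-2(5H)-one | CC1=C(CC/C(C)=C/CC/C(CO[Si](C)(C)C(C)(C)C)=C\C[C@@H]2OC(=O)C=C2OCC=C)C(C)(C)CCC1
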